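Start from how slow the earlier runs are. After an early burst, the summer run had 2.3% of target at 2.50 min, and from then on it gained 0.00337 min⁻¹ of the charge. The autumn run, with more impurity, read 1.6% at 20.0 min.

the same everywhere: starting material 0.80 M

| run | second substrate | coupling partner | free catalyst | impurity | remark |
|---|---|---|---|---|---|
| summer | 1.6 M | 0.88 M | 8 mM | 4.8 mM | run made earlier |
| autumn | 1.6 M | 0.88 M | 8 mM | 7.5 mM | run made earlier |
| midnight | 1.6 M | 0.44 M | 8 mM | 3.4 mM | run made earlier |
| flask | 1.60 M | 0.880 M | 8.0 mM | 3.4 mM |  |

| run | time / min | target / % | starting material / % |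
|---|---|---|---|
| summer | 1.50 | 1.3 | 99.2 |
| summer | 2.50 | 2.3 | 98.0 |
| summer | 4.00 | 2.8 | 97.7 |
| summer | 6.00 | 3.0 | 96.3 |
| summer | 8.00 | 3.8 | 96.3 |
| summer | 12.0 | 5.0 | 94.4 |
| summer | 20.0 | 8.2 | 91.7 |
| autumn | 1.50 | 0 | 99.1 |
| autumn | 2.50 | 1.1 | 99.9 |
| autumn | 4.00 | 0 | 99.3 |
| autumn | 6.00 | 0.6 | 99.6 |
| autumn | 8.00 | 0.8 | 99.1 |
| autumn | 12.0 | 2.2 | 98.9 |
| autumn | 20.0 | 1.6 | 99.2 |
| midnight | 2.00 | 1.4 | 99.1 |
| midnight | 5.00 | 2.8 | 97.7 |
| midnight | 10.0 | 3.5 | 96.1 |
| midnight | 15.0 | 5.1 | 95.6 |
| midnight | 20.0 | 5.3 | 94.6 |

(readings scatter by 0.5 percentage points)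

1. apparent order in second substrate when 10% of the starting material are converted (percent change of the rate of making target for one percent more second substrate charged)
2. apparent order in coupling partner when 10% of the starting material are converted (percent change of the rate of making target for one percent more coupling partner charged)

- no earlier run changes the charge of second substrate; that part of a forecast is a guess

Climb the ladder of times from the bottom. On my reading, the first rung, over before the steady stretch begins, is the impurity taking catalyst away one for one. So the number to carry is the surviving catalyst, the catalyst charged minus the impurity charged: 3.20 mM in the summer run, 4.60 mM in the midnight run and 4.60 mM in this flask.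

The second rung is the burst, and the third is the steady slope. The midnight run, with 0.44 M of coupling partner against the summer run's 0.88 M, gains 0.00217 min⁻¹ of the charge after 2.00 min. Per surviving catalyst, the summer slope is 2.23 times the midnight slope, which I read as an order of 1.16 in coupling partner.

The last rung is the time asked about. Scaling the summer slope to this flask's surviving catalyst, adding the summer burst and counting converted starting material as target, I estimate 10% conversion in this flask at about 18.4 min, later than the burst.

The forecast gives 0.95 (0.55 to 1.35) for coupling partner, lower than my reading. For second substrate it gives 0.5 (−0.2 to 1.2), saying: “No run varies the second substrate, so its order is a guess”.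

    starting material + free catalyst ⇌ catalyst intermediate A (K = 0.590 L mol⁻¹, k = 0.110 L mol⁻¹ s⁻¹)
    coupling partner + catalyst intermediate A → free catalyst + target (k = 0.670 L mol⁻¹ s⁻¹)
    second substrate + free catalyst ⇌ catalyst intermediate B (K = 15.0 L mol⁻¹, k = 0.120 L mol⁻¹ s⁻¹)
    coupling partner + catalyst intermediate B → free catalyst + second product (k = 0.100 L mol⁻¹ s⁻¹)
    free catalyst → spent catalyst A (k = 3.40 × 10⁻⁴ s⁻¹)
    free catalyst + impurity → spent catalyst B (k = 82.0 L mol⁻¹ s⁻¹)

The flask gives −1.0 in second substrate and 1.5 in coupling partner. At 20.0 min in this flask, catalyst intermediate B, the resting state of the round at 35.4% of the catalyst charged, holds 61.5% of the surviving catalyst. At 16.8 min, each unit of surviving catalyst in this flask makes target at 0.804 min⁻¹. The autumn run has the same charges of coupling partner and second substrate but 0.500 mM of surviving catalyst, so that turnover, held steady, estimates 1.00% of target by 20.0 min, and the autumn run read 1.6%.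

(Readings and results stem from a simulated flask from invented constants, and the scatter is random.)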